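## Structural features

The target is a chroman-4-one in which benzene ring A is fused through C4a and C8a to ring B (O1, C2, C3 and the C4 ketone). Ring A is hexasubstituted: oxygens at C5 (free OH, hydrogen-bonded to the C4 carbonyl), C7 (OMe) and C8a (ring oxygen O1) alternate with carbon substituents at C4a (the ketone), C6 (prenyl) and C8 (the benzylic carbon of a 3-phenylpropanoic acid chain). There are three stereocentres: C2 (S) and C3 (R) are adjacent in ring B and carry cis methyl groups, whereas the benzylic centre on C8 (R) is insulated from them by C8a and O1, so it cannot direct ring B and must be set on its own. The cis C3 centre, alpha to the ketone, is the less stable epimer and is lost by enolisation or by ring opening and re-closure under base or a chelating Lewis acid. The prenyl group tolerates neither hydrogenation nor strong acid, which would cyclise it onto O5, and a C1 carboxyl derivative lactonises onto any free phenol at C7 or C8a. The real difficulty is regiochemical: a benzene with six different substituents whose three oxygens must end in three different states. The key step exploits the alternation of oxygen and carbon around ring A: a heteroatom-substituted alkyne brings C8 and C8a (carbon, then oxygen) and a vinylketene brings C7, C4a, C5 and C6, so the three oxygens are born as OH, O-silyl and O-ethyl.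

## Logic of the disconnections

33 to 32: the O5–H bond is traced back to an O5–ethyl bond. O5 has to stay blocked until ring B exists, because a free O5 would compete with O1 in the ring closure, and ethyl is the mark that the benzannulation puts on this oxygen. Nothing is gained in size; the gain is regiocontrol over the two oxygens that flank C4a. The forward step must cleave one alkyl aryl ether next to a second one (C7–OMe) without enolising C3 or exposing the prenyl group to acid.

32 to 30: the C1 carboxyl is taken back to a primary alcohol. An ester at C1 could not be carried through the acetylide chemistry and would lactonise onto O7–H or O1–H as soon as either is free; the alcohol can do neither. The gain is one spectator group that serves unchanged from 4 to 30. The demand is a late oxidation that is close to neutral and is run before any phenol is unmasked.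

30 to 28: the O1–C2 bond is cut (conjugate addition in reverse). This removes ring B and both of its stereocentres at once and leaves an achiral enone side chain. The forward step must add O1 to one face of the enone under catalyst control and protonate C3 kinetically.

28 to 27 to 24 + 25: the C4–C3 bond is cut between an aldehyde carbon on ring A and a four-carbon alkenyl nucleophile, and the C4 carbonyl is taken back to a carbinol. Cutting here avoids a Friedel–Crafts acylation on a ring that already carries the prenyl group, and the whole side chain comes from a purchased bromide. The demand is retention of alkene geometry through the metalation and an oxidation selective for the doubly activated alcohol.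

24 to 22: the C4a–C4 bond is cut. C4a is the only ring position that still bears hydrogen and lies ortho to the free O1–H, so a phenoxide-directed formylation can find it without any acid. The gain is a pentasubstituted phenol without a carbonyl group. The demand is C-selective formylation at a carbon flanked by two oxygens, with the primary alcohol left free.

22 to 21 to 20: the two O–Si bonds are restored and the O7–CH3 bond is cut. Methylation precedes desilylation, so O7 and O1 are never free at the same time. The gain is the oxygen pattern of the benzannulation product, with one free phenol at a time. The demand is alkylation of a phenol with two ortho substituents under conditions that leave the aryl silyl ether in place.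

20 to 18 to 14 + 17, and 17 to 15: the C6–C1' bond of the prenyl group is cut as a [3,3] shift from O7, and the O7–C bond as an allylic etherification. The free O7–H of 14 is used twice, first to carry the prenyl unit to C6 and then to become the methyl ether. The gain is a ring with only four substituents and a purchased tertiary alcohol. The demand is the tertiary (branched) ether in the etherification, since only that isomer rearranges to the linear prenyl group.

14 to 8 + 9: the C7–C8, C4a–C8a and C6–C7 bonds are cut. Ring A falls apart into an alkyne and a four-carbon ketene precursor, and every later regiochemical problem is reduced to the orientation of one cycloaddition. The demand is a thermal cascade that leaves the propargylic stereocentre alone.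

8 to 5: the O–C(sp) bond and both O–Si bonds are cut. The terminal alkyne is oxidised at carbon and silylated, and the side-chain hydroxyl is silylated in the same flask, which saves a protection step. The demand is oxygen transfer to the acetylide carbon in the presence of an alkoxide, with base stoichiometry exact enough to spare the propargylic C–H.

5 to 4 to 3 to 1 + 2: the bond between the benzylic carbon and the alkyne carbon is cut as a catalytic asymmetric conjugate alkynylation, so the stereocentre and the correct chain length come in one step from two purchased materials. A route through desymmetrisation of a symmetrical diacid derivative was set aside: its acid arm would have to become the ethynyl group without gain of carbon, whereas the usual aldehyde-to-alkyne homologations add one and would place a methylene between stereocentre and alkyne. The demand is facial control by the ligand and suppression of alkyne dimerisation.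

## Other disconnections considered

Alternative 1: The cut is C2–C3. The precursor would be the diazo ketone A1, in which ring A is complete, C4a carries a 2-diazopropanoyl group, O1 is an ethyl ether and O5 an acetate. A chiral carboxylate dimer of divalent rhodium would decompose the diazo group of A1, and the carbenoid at C3 would insert into a methylene C–H of the O1 ethyl group to give the cis-chromanone A2, the O5-acetyl methyl ester of 33.
- In its favour: ring B and both stereocentres form in one step from an achiral side chain, and insertion next to an ether oxygen is an activated, cis-favouring process. The ring-forming event is one step against the four (steps 11 to 14) of the chosen plan, and on that count it is the better, although A1 has first to be assembled.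
- Against it here: the carbenoid from A1 carries an alpha methyl group, so 1,2-hydride shift competes. It also has the ether oxygen (ylide formation and 1,2-shift), the prenyl alkene and allylic C–H bonds within reach. Closure of a six-membered ring by insertion is less general than closure of a five-membered one. The diazo group of A1 must be installed on a carbonyl flanked by two ortho substituents in the presence of a second enolisable ester. The acetate and methyl ester of A2 must afterwards be cleaved by base from a cis-chromanone.
- Comparison: both plans rely on a chiral catalyst for C2 and C3, and in that they are equal. Alternative 1 does nothing for ring A, which would still need a benzannulation or a phloroglucinol starting point. The chosen plan is the safer on chemoselectivity and on the end-game.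

Alternative 2: The cuts are C4a–C4, C4–C3 and O1–C2. An ortho-iodophenol A3 (iodine on C4a, free O1–H, O5 as methoxymethyl ether), buta-1,2-diene A4 and carbon monoxide A5 would be joined by a zerovalent palladium catalyst. The arylpalladium would take up A5, the acyl group would add to the central allene carbon, and the phenoxide would close onto the methyl-bearing allyl terminus, giving the 3-methylenechromanone A6.
- In its favour: three bonds and the whole ring-B skeleton come in one convergent step from very simple partners, which is the better step economy. The methoxymethyl group at O5 of A6 is also easier to remove at the end than the ethyl group of the chosen plan, a point on which it is the better.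
- Against it here: attack at the substituted rather than the unsubstituted allyl terminus is not assured. Asymmetric induction at C2 in this annulation has no secure basis. Oxidative addition at the iodide of A3, flanked by two oxygens, is slow. C3 must then be set in a separate reduction of the exocyclic alkene of A6 that has to spare the prenyl group, which rules out ordinary hydrogenation.
- Comparison: Alternative 2 wins on convergence and loses on stereocontrol, since it sets C2 and C3 in two uncertain operations where the chosen plan sets them in one catalysed cyclisation of a known type.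

Alternative 3: The cut is O1–C2, as in the chosen plan, but made by substitution. An anti-configured 3-hydroxy-2-methylbutanoyl unit, derived from methyl (R)-3-hydroxybutanoate A7 by Fráter–Seebach methylation, would be attached to C4a to give the seco-alcohol A8. Mitsunobu activation (phosphine and azodicarboxylate) would let O1 displace the secondary hydroxyl of A8 with inversion, giving the cis-chromanone A9.
- In its favour: both ring-B centres come from the chiral pool and a substrate-controlled alkylation, so their absolute configuration is known in advance and does not depend on the facial selectivity of a catalyst. On certainty of configuration it is the better.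
- Against it here: the beta-hydroxy ketone of A8 can lose water by an E1cB path under activation, after which ring closure would proceed without stereocontrol. Joining the acyl unit to C4a without epimerising its alpha carbon, and without a Lewis acid that harms the prenyl group, needs an aryl-metal route and a protected hydroxyl, which costs steps.
- Comparison: the two plans close the same bond and are equal in leaving the final deprotections to be done on a cis-chromanone. The chosen plan needs only a catalytic source of chirality and no extra protecting group on the side unit.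

Key step: step 5

Remark on the chemistry: C1 of the propanoate chain is carried through the key step as a triisopropylsilyl-protected primary alcohol instead of a methyl ester, because an ester would not survive acetylide formation and oxidation; this changes a spectator group only, and the carbon skeleton of 8 and 14, the three bonds formed and the ring closed in step 5 are unaffected.

## Route

Step 1
Reactants: 1 (E)-cinnamaldehyde; 2 (triisopropylsilyl)acetylene
Product: 3 (R)-3-phenyl-5-(triisopropylsilyl)pent-4-ynal
Conditions: [Rh(OAc)(C2H4)2]2 (2.5 mol %), DTBM-SEGPHOS (5.5 mol %; the enantiomer that directs attack to the Re face of C3), 2 (2 equiv), MeOH, 40 °C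
Reagents that add atoms: none
Why: Asymmetric conjugate alkynylation of an enal with a bulky silylacetylene under monovalent rhodium–bisphosphine catalysis; the alkynylrhodium adds to the beta carbon and methanol protonates the resulting oxa-allyl species. The bulky silyl group and ligand suppress alkyne dimerisation, and the ligand fixes the face: Re-face delivery gives the R aldehyde.

Step 2
Reactants: 3 (R)-3-phenyl-5-(triisopropylsilyl)pent-4-ynal
Product: 4 (R)-3-phenyl-5-(triisopropylsilyl)pent-4-yn-1-ol
Conditions: NaBH4 (0.6 equiv), MeOH, 0 °C
Reagents that add atoms: none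
Why: Borohydride reduction of the aldehyde; the stereocentre is beta to the carbonyl and cannot enolise. The alcohol level is the form in which C1 survives acetylide chemistry and cannot lactonise later.

Step 3
Reactants: 4 (R)-3-phenyl-5-(triisopropylsilyl)pent-4-yn-1-ol
Product: 5 (S)-3-phenylpent-4-yn-1-ol
Conditions: TBAF (1.2 equiv), THF, 0 °C to rt
Reagents that add atoms: none
Why: Fluoride-induced protodesilylation of the alkynylsilane; no bond at the stereocentre is touched. The descriptor changes from R to S only because phenyl outranks an unsubstituted ethynyl group.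

Step 4
Reactants: 5 (S)-3-phenylpent-4-yn-1-ol
Product: 8 (R)-triisopropyl{[3-phenyl-5-(triisopropylsilyloxy)pent-1-yn-1-yl]oxy}silane, via dilithium alkoxide–acetylide 6 (not isolated), via dilithium alkoxide–ynolate 7 (not isolated)
Conditions: n-BuLi (2.05 equiv), THF, −78 °C; LiOOt-Bu (1.2 equiv, from t-BuOOH and LiHMDS, THF, −78 °C), −78 to 0 °C; TIPSOTf (2.5 equiv), −78 to 0 °C; chromatography on Et3N-deactivated silica
Reagents that add atoms: tert-butyl hydroperoxide, CC(C)(C)OO; triisopropylsilyl trifluoromethanesulfonate, CC(C)[Si](OS(=O)(=O)C(F)(F)F)(C(C)C)C(C)C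
Why: Acetylide oxidation to an ynolate: lithium tert-butyl peroxide transfers electrophilic oxygen to the acetylide carbon of 6, and the bulky silyl triflate then silylates the ynolate on oxygen and the alkoxide in the same flask. With C1 at the alcohol level there is no enolisable or electrophilic site to compete, and exact base stoichiometry leaves the propargylic C–H alone.

Step 5
Reactants: 8 (R)-triisopropyl{[3-phenyl-5-(triisopropylsilyloxy)pent-1-yn-1-yl]oxy}silane; 9 3-ethoxycyclobut-2-en-1-one
Product: 14 (R)-5-ethoxy-2-[1-phenyl-3-(triisopropylsilyloxy)propyl]-3-(triisopropylsilyloxy)phenol, via (1-ethoxyvinyl)ketene 10 (not isolated), via vinylcyclobutenone 11 (not isolated), via dienylketene 12 (not isolated), via cyclohexadienone 13 (not isolated)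
Conditions: 9 (1.5 equiv, added over 4 h), toluene (0.1 M), 110 °C, sealed vessel, 12 h
Reagents that add atoms: none
Why: Proposed new method: thermal four-electron electrocyclic opening of 9 gives vinylketene 10, whose electrophilic carbonyl carbon bonds to the alkyne carbon remote from oxygen (C8, the nucleophilic terminus of the siloxyalkyne) in a regiospecific [2+2] cycloaddition that forms C7–C8 and C4a–C8a and gives cyclobutenone 11. A second four-electron opening gives dienylketene 12, and a six-electron electrocyclisation forms C6–C7 and closes ring A as dienone 13, which tautomerises to phenol 14. The closest known reaction type is the Danheiser benzannulation of 3-alkyl- and 3-arylcyclobutenones with siloxyalkynes to resorcinol monosilyl ethers; new here are the 3-alkoxy donor on the four-membered ring (a vinylogous ester that opens less readily, hence 110 °C) and a stereogenic propargylic carbon on the alkyne. Ring A is closed in the electrocyclic, disrotatory six-electron mode. No stereocentre is created, and the benzylic C–H is not engaged under neutral thermal conditions, so the R configuration should be retained. The selectivity needed is the orientation of the [2+2] step, which the polarisation of the alkyne by its siloxy group secures, so that O7 appears as free OH, O1 as silyl ether and O5 as ethyl ether. Slow addition of 9 keeps the ketene concentration low, so that it is intercepted by 8 and not by the product phenol.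

Step 6
Reactants: 15 2-methylbut-3-en-2-ol
Product: 17 tert-butyl (2-methylbut-3-en-2-yl) carbonate, via lithium 2-methylbut-3-en-2-olate 16 (not isolated)
Conditions: n-BuLi (1.05 equiv), THF, 0 °C; Boc2O (1.1 equiv), 0 °C to rt
Reagents that add atoms: di-tert-butyl dicarbonate, CC(C)(C)OC(=O)OC(=O)OC(C)(C)C
Why: O-acylation of the tertiary lithium alkoxide with the dicarbonate gives the mixed carbonate, the ionisable partner for the allylic etherification.

Step 7
Reactants: 14 (R)-5-ethoxy-2-[1-phenyl-3-(triisopropylsilyloxy)propyl]-3-(triisopropylsilyloxy)phenol; 17 tert-butyl (2-methylbut-3-en-2-yl) carbonate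
Product: 18 (R)-triisopropyl{3-[4-ethoxy-2-(2-methylbut-3-en-2-yloxy)-6-(triisopropylsilyloxy)phenyl]-3-phenylpropoxy}silane
Conditions: Pd(PPh3)4 (3 mol %), 17 (1.3 equiv), THF, 0 °C
Reagents that add atoms: none
Why: Tsuji–Trost O-allylation: zerovalent palladium ionises 17 with loss of CO2, the tert-butoxide formed deprotonates the phenol, and the phenoxide attacks the more substituted allyl terminus at low temperature to give the tertiary (reverse-prenyl) ether. The reaction is stopped at full conversion so that this kinetic ether does not isomerise to the linear one.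

Step 8
Reactants: 18 (R)-triisopropyl{3-[4-ethoxy-2-(2-methylbut-3-en-2-yloxy)-6-(triisopropylsilyloxy)phenyl]-3-phenylpropoxy}silane
Product: 20 (R)-3-ethoxy-2-(3-methylbut-2-en-1-yl)-6-[1-phenyl-3-(triisopropylsilyloxy)propyl]-5-(triisopropylsilyloxy)phenol, via ortho-dienone 19 (not isolated)
Conditions: toluene, 110 °C
Reagents that add atoms: none
Why: Aromatic Claisen rearrangement ([3,3]) of the tertiary allyl aryl ether; of the two ortho carbons only C6 carries hydrogen, so dienone 19 re-aromatises, and the allyl inversion turns the reverse-prenyl ether into the linear prenyl group. Attack at the substituted ortho carbon C8 is reversible and unproductive.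

Step 9
Reactants: 20 (R)-3-ethoxy-2-(3-methylbut-2-en-1-yl)-6-[1-phenyl-3-(triisopropylsilyloxy)propyl]-5-(triisopropylsilyloxy)phenol
Product: 21 (R)-triisopropyl{3-[4-ethoxy-2-methoxy-3-(3-methylbut-2-en-1-yl)-6-(triisopropylsilyloxy)phenyl]-3-phenylpropoxy}silane
Conditions: MeI (3 equiv), K2CO3 (2 equiv), acetone, 50 °C
Reagents that add atoms: iodomethane, CI
Why: Williamson methylation of the only free phenol; anhydrous carbonate leaves both silyl ethers in place, so O1 stays masked.

Step 10
Reactants: 21 (R)-triisopropyl{3-[4-ethoxy-2-methoxy-3-(3-methylbut-2-en-1-yl)-6-(triisopropylsilyloxy)phenyl]-3-phenylpropoxy}silane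
Product: 22 5-ethoxy-2-[(R)-3-hydroxy-1-phenylpropyl]-3-methoxy-4-(3-methylbut-2-en-1-yl)phenol
Conditions: TBAF (2.5 equiv), THF, 0 °C to rt; aq. NH4Cl
Reagents that add atoms: none
Why: Fluoride cleaves the aryl and the alkyl silyl ether in one operation. With O7 methylated and no carbonyl at C1, the freed O1–H has nothing to lactonise onto.

Step 11
Reactants: 22 5-ethoxy-2-[(R)-3-hydroxy-1-phenylpropyl]-3-methoxy-4-(3-methylbut-2-en-1-yl)phenol
Product: 24 6-ethoxy-2-hydroxy-3-[(R)-3-hydroxy-1-phenylpropyl]-4-methoxy-5-(3-methylbut-2-en-1-yl)benzaldehyde, via hydroxymethylphenol 23 (not isolated)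
Conditions: MgCl2 (2 equiv), Et3N (4 equiv), (CH2O)n (6 equiv), MeCN, reflux; dilute HCl work-up
Reagents that add atoms: paraformaldehyde (as formaldehyde), C=O
Why: Magnesium-mediated ortho-formylation of a phenol (Casnati–Skattebøl reaction): the magnesium phenoxide delivers formaldehyde to the only free ortho carbon, C4a, and the hydroxymethyl intermediate is oxidised by a second formaldehyde. The conditions are not acidic, so the prenyl group never meets a Friedel–Crafts Lewis acid.

Step 12
Reactants: 24 6-ethoxy-2-hydroxy-3-[(R)-3-hydroxy-1-phenylpropyl]-4-methoxy-5-(3-methylbut-2-en-1-yl)benzaldehyde; 25 (E)-2-bromobut-2-ene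
Product: 27 (E)-1-{6-ethoxy-2-hydroxy-3-[(R)-3-hydroxy-1-phenylpropyl]-4-methoxy-5-(3-methylbut-2-en-1-yl)phenyl}-2-methylbut-2-en-1-ol (both carbinol epimers), via (Z)-but-2-en-2-yllithium 26 (not isolated)
Conditions: 25 (3.5 equiv), t-BuLi (7 equiv), Et2O, −78 °C; then 24 in THF, −78 to −30 °C; aq. NH4Cl
Reagents that add atoms: none
Why: Bromine–lithium exchange with retention gives the alkenyllithium with its two methyl groups cis; after two equivalents have deprotonated the hydroxyl groups it adds to the aldehyde. The carbinol centre forms as a mixture, which does not matter because it is oxidised in the next step.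

Step 13
Reactants: 27 (E)-1-{6-ethoxy-2-hydroxy-3-[(R)-3-hydroxy-1-phenylpropyl]-4-methoxy-5-(3-methylbut-2-en-1-yl)phenyl}-2-methylbut-2-en-1-ol
Product: 28 (E)-1-{6-ethoxy-2-hydroxy-3-[(R)-3-hydroxy-1-phenylpropyl]-4-methoxy-5-(3-methylbut-2-en-1-yl)phenyl}-2-methylbut-2-en-1-one
Conditions: MnO2 (activated, 15 equiv), CH2Cl2, rt
Reagents that add atoms: none
Why: MnO2 oxidises the alcohol that is both benzylic and allylic and leaves the saturated primary alcohol, the phenol and the prenyl group alone. The neutral medium avoids premature, uncatalysed ring closure of the tigloyl ketone.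

Step 14
Reactants: 28 (E)-1-{6-ethoxy-2-hydroxy-3-[(R)-3-hydroxy-1-phenylpropyl]-4-methoxy-5-(3-methylbut-2-en-1-yl)phenyl}-2-methylbut-2-en-1-one
Product: 30 (2S,3R)-5-ethoxy-8-[(R)-3-hydroxy-1-phenylpropyl]-7-methoxy-2,3-dimethyl-6-(3-methylbut-2-en-1-yl)chroman-4-one, via C3 enol 29 (not isolated)
Conditions: quinidine (15 mol %), chlorobenzene, 15 °C
Reagents that add atoms: none
Why: Cinchona-alkaloid-catalysed intramolecular oxa-Michael addition of an ortho-tigloylphenol: the quinuclidine nitrogen activates the phenol, the alkaloid hydroxyl hydrogen-bonds the enone, and O1 adds to one face of the beta carbon to set C2 as S. Enol 29 is then protonated anti to the pseudo-axial C2 methyl group, which sets C3 as R (cis, the kinetic product). O5 is still an ethyl ether, so only O1 can cyclise.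

Step 15
Reactants: 30 (2S,3R)-5-ethoxy-8-[(R)-3-hydroxy-1-phenylpropyl]-7-methoxy-2,3-dimethyl-6-(3-methylbut-2-en-1-yl)chroman-4-one
Product: 32 (R)-3-[(2S,3R)-5-ethoxy-7-methoxy-2,3-dimethyl-6-(3-methylbut-2-en-1-yl)-4-oxochroman-8-yl]-3-phenylpropanoic acid, via aldehyde 31 (not isolated)
Conditions: TEMPO (0.2 equiv), PhI(OAc)2 (2.5 equiv), MeCN/pH 7 phosphate buffer (1:1), 0 °C to rt
Reagents that add atoms: water, O
Why: Oxoammonium-mediated oxidation of the primary alcohol through the aldehyde and its hydrate to the acid, under near-neutral conditions that do not enolise C3. With O5 still alkylated there is no free phenol for the iodane to dearomatise, and with O7 and O1 both capped the acid cannot lactonise.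

Step 16
Reactants: 32 (R)-3-[(2S,3R)-5-ethoxy-7-methoxy-2,3-dimethyl-6-(3-methylbut-2-en-1-yl)-4-oxochroman-8-yl]-3-phenylpropanoic acid
Product: 33 (R)-3-[(2S,3R)-5-hydroxy-7-methoxy-2,3-dimethyl-6-(3-methylbut-2-en-1-yl)-4-oxochroman-8-yl]-3-phenylpropanoic acid
Conditions: MgI2·OEt2 (4 equiv), toluene/Et2O, rt; cold aq. citric acid
Reagents that add atoms: none
Why: Chelation-directed ether cleavage: magnesium bridges the C4 carbonyl and O5, and iodide removes the ethyl group by SN2, so the non-chelated C7 methyl ether is not touched; one equivalent of the salt is taken up by the carboxylate. No amine base is present and the temperature stays at ambient, to avoid enolisation at C3; the mild Lewis acid spares the prenyl group.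

## Compound list

1 | (E)-cinnamaldehyde | O=C/C=C/c1ccccc1 | starting material
2 | (triisopropylsilyl)acetylene | C#C[Si](C(C)C)(C(C)C)C(C)C | starting material
3 | (R)-3-phenyl-5-(triisopropylsilyl)pent-4-ynal | CC(C)[Si](C(C)C)(C(C)C)C#C[C@H](CC=O)c1ccccc1 | intermediate
4 | (R)-3-phenyl-5-(triisopropylsilyl)pent-4-yn-1-ol | CC(C)[Si](C(C)C)(C(C)C)C#C[C@H](CCO)c1ccccc1 | intermediate
5 | (S)-3-phenylpent-4-yn-1-ol | C#C[C@H](CCO)c1ccccc1 | intermediate
6 | dilithium (S)-3-phenylpent-4-yn-5-id-1-olate (alkoxide and acetylide of 5) | [Li+].[Li+].[C-]#C[C@H](CC[O-])c1ccccc1 | intermediate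
7 | dilithium (R)-3-phenylpent-1-yne-1,5-bis(olate) (alkoxide and ynolate) | [Li+].[Li+].[O-]C#C[C@H](CC[O-])c1ccccc1 | intermediate
8 | (R)-triisopropyl{[3-phenyl-5-(triisopropylsilyloxy)pent-1-yn-1-yl]oxy}silane | CC(C)[Si](C(C)C)(C(C)C)OC#C[C@H](CCO[Si](C(C)C)(C(C)C)C(C)C)c1ccccc1 | intermediate
9 | 3-ethoxycyclobut-2-en-1-one | CCOC1=CC(=O)C1 | starting material
10 | 3-ethoxybuta-1,3-dien-1-one [(1-ethoxyvinyl)ketene] | C=C(OCC)C=C=O | intermediate
11 | 4-(1-ethoxyvinyl)-2-[(R)-1-phenyl-3-(triisopropylsilyloxy)propyl]-3-(triisopropylsilyloxy)cyclobut-2-en-1-one (C4 epimers) | C=C(OCC)C1C(=O)C([C@H](CCO[Si](C(C)C)(C(C)C)C(C)C)c2ccccc2)=C1O[Si](C(C)C)(C(C)C)C(C)C | intermediate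
12 | (3E)-5-ethoxy-2-[(R)-1-phenyl-3-(triisopropylsilyloxy)propyl]-3-(triisopropylsilyloxy)hexa-1,3,5-trien-1-one | C=C(OCC)/C=C(O[Si](C(C)C)(C(C)C)C(C)C)\C(=C=O)[C@H](CCO[Si](C(C)C)(C(C)C)C(C)C)c1ccccc1 | intermediate
13 | 5-ethoxy-2-[(R)-1-phenyl-3-(triisopropylsilyloxy)propyl]-3-(triisopropylsilyloxy)cyclohexa-2,4-dien-1-one | O=C1CC(OCC)=CC(O[Si](C(C)C)(C(C)C)C(C)C)=C1[C@H](CCO[Si](C(C)C)(C(C)C)C(C)C)c1ccccc1 | intermediate
14 | (R)-5-ethoxy-2-[1-phenyl-3-(triisopropylsilyloxy)propyl]-3-(triisopropylsilyloxy)phenol | CCOc1cc(O)c([C@H](CCO[Si](C(C)C)(C(C)C)C(C)C)c2ccccc2)c(O[Si](C(C)C)(C(C)C)C(C)C)c1 | intermediate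
15 | 2-methylbut-3-en-2-ol | C=CC(C)(C)O | starting material
16 | lithium 2-methylbut-3-en-2-olate | [Li+].[O-]C(C)(C)C=C | intermediate
17 | tert-butyl (2-methylbut-3-en-2-yl) carbonate | C=CC(C)(C)OC(=O)OC(C)(C)C | intermediate
18 | (R)-triisopropyl{3-[4-ethoxy-2-(2-methylbut-3-en-2-yloxy)-6-(triisopropylsilyloxy)phenyl]-3-phenylpropoxy}silane | CCOc1cc(OC(C)(C)C=C)c([C@H](CCO[Si](C(C)C)(C(C)C)C(C)C)c2ccccc2)c(O[Si](C(C)C)(C(C)C)C(C)C)c1 | intermediate
19 | 5-ethoxy-6-(3-methylbut-2-en-1-yl)-2-[(R)-1-phenyl-3-(triisopropylsilyloxy)propyl]-3-(triisopropylsilyloxy)cyclohexa-2,4-dien-1-one (C6 epimers) | O=C1C([C@H](CCO[Si](C(C)C)(C(C)C)C(C)C)c2ccccc2)=C(O[Si](C(C)C)(C(C)C)C(C)C)C=C(OCC)C1CC=C(C)C | intermediate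
20 | (R)-3-ethoxy-2-(3-methylbut-2-en-1-yl)-6-[1-phenyl-3-(triisopropylsilyloxy)propyl]-5-(triisopropylsilyloxy)phenol | CCOc1cc(O[Si](C(C)C)(C(C)C)C(C)C)c([C@H](CCO[Si](C(C)C)(C(C)C)C(C)C)c2ccccc2)c(O)c1CC=C(C)C | intermediate
21 | (R)-triisopropyl{3-[4-ethoxy-2-methoxy-3-(3-methylbut-2-en-1-yl)-6-(triisopropylsilyloxy)phenyl]-3-phenylpropoxy}silane | CCOc1cc(O[Si](C(C)C)(C(C)C)C(C)C)c([C@H](CCO[Si](C(C)C)(C(C)C)C(C)C)c2ccccc2)c(OC)c1CC=C(C)C | intermediate
22 | 5-ethoxy-2-[(R)-3-hydroxy-1-phenylpropyl]-3-methoxy-4-(3-methylbut-2-en-1-yl)phenol | CCOc1cc(O)c([C@H](CCO)c2ccccc2)c(OC)c1CC=C(C)C | intermediate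
23 | 3-ethoxy-2-(hydroxymethyl)-6-[(R)-3-hydroxy-1-phenylpropyl]-5-methoxy-4-(3-methylbut-2-en-1-yl)phenol | CCOc1c(CO)c(O)c([C@H](CCO)c2ccccc2)c(OC)c1CC=C(C)C | intermediate
24 | 6-ethoxy-2-hydroxy-3-[(R)-3-hydroxy-1-phenylpropyl]-4-methoxy-5-(3-methylbut-2-en-1-yl)benzaldehyde | CCOc1c(C=O)c(O)c([C@H](CCO)c2ccccc2)c(OC)c1CC=C(C)C | intermediate
25 | (E)-2-bromobut-2-ene | C/C=C(\C)Br | starting material
26 | (Z)-but-2-en-2-yllithium (methyl groups cis) | C/C=C(\C)[Li] | intermediate
27 | (E)-1-{6-ethoxy-2-hydroxy-3-[(R)-3-hydroxy-1-phenylpropyl]-4-methoxy-5-(3-methylbut-2-en-1-yl)phenyl}-2-methylbut-2-en-1-ol (carbinol epimers) | C/C=C(\C)C(O)c1c(OCC)c(CC=C(C)C)c(OC)c([C@H](CCO)c2ccccc2)c1O | intermediate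
28 | (E)-1-{6-ethoxy-2-hydroxy-3-[(R)-3-hydroxy-1-phenylpropyl]-4-methoxy-5-(3-methylbut-2-en-1-yl)phenyl}-2-methylbut-2-en-1-one | C/C=C(\C)C(=O)c1c(OCC)c(CC=C(C)C)c(OC)c([C@H](CCO)c2ccccc2)c1O | intermediate
29 | (S)-5-ethoxy-8-[(R)-3-hydroxy-1-phenylpropyl]-7-methoxy-2,3-dimethyl-6-(3-methylbut-2-en-1-yl)-2H-chromen-4-ol | COc1c(CC=C(C)C)c(OCC)c2c(c1[C@H](CCO)c1ccccc1)O[C@@H](C)C(C)=C2O | intermediate
30 | (2S,3R)-5-ethoxy-8-[(R)-3-hydroxy-1-phenylpropyl]-7-methoxy-2,3-dimethyl-6-(3-methylbut-2-en-1-yl)chroman-4-one | COc1c(CC=C(C)C)c(OCC)c2c(c1[C@H](CCO)c1ccccc1)O[C@@H](C)[C@@H](C)C2=O | intermediate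
31 | (R)-3-[(2S,3R)-5-ethoxy-7-methoxy-2,3-dimethyl-6-(3-methylbut-2-en-1-yl)-4-oxochroman-8-yl]-3-phenylpropanal | COc1c(CC=C(C)C)c(OCC)c2c(c1[C@H](CC=O)c1ccccc1)O[C@@H](C)[C@@H](C)C2=O | intermediate
32 | (R)-3-[(2S,3R)-5-ethoxy-7-methoxy-2,3-dimethyl-6-(3-methylbut-2-en-1-yl)-4-oxochroman-8-yl]-3-phenylpropanoic acid | COc1c(CC=C(C)C)c(OCC)c2c(c1[C@H](CC(=O)O)c1ccccc1)O[C@@H](C)[C@@H](C)C2=O | intermediate
33 | (R)-3-[(2S,3R)-5-hydroxy-7-methoxy-2,3-dimethyl-6-(3-methylbut-2-en-1-yl)-4-oxochroman-8-yl]-3-phenylpropanoic acid | COc1c(CC=C(C)C)c(O)c2c(c1[C@H](CC(=O)O)c1ccccc1)O[C@@H](C)[C@@H](C)C2=O | target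

## Step count and least certain steps

Total step count: 16. Longest linear sequence: 15 steps (steps 1 to 5 and 7 to 16); step 6 is a one-step side branch that prepares carbonate 17.

Step 5 (key step). The donor-substituted cyclobutenone may open too slowly. Thermal silyl migration or oligomerisation of the siloxyalkyne, dimerisation of the ketene, or O-acylation of the new phenol by a second ketene could then outrun the cycloaddition.
The fallback uses only known reaction types: ring A is taken from a preformed phloroglucinol nucleus, and the benzylic centre is set by a catalytic asymmetric conjugate reduction. It replaces the whole alkyne branch (compounds 1 to 13), so it sets out not from a compound of the route but, in place of 1, from purchased 5,7-dihydroxy-4-phenyl-2H-chromen-2-one F1, and it comes back to the route at 14. Ethylation of the less hindered 7-hydroxyl (EtI, K2CO3, acetone; the 5-hydroxyl is shielded by the peri phenyl group) would give 7-ethoxy-5-hydroxy-4-phenyl-2H-chromen-2-one F2. Silylation (TIPSOTf, 2,6-lutidine) would give 7-ethoxy-4-phenyl-5-(triisopropylsilyloxy)-2H-chromen-2-one F3. Copper hydride conjugate reduction of this 4-arylcoumarin (Cu(OAc)2, DTBM-SEGPHOS in the enantiomer that leads to the R lactone, (EtO)2MeSiH, t-BuOH, toluene) would give (R)-7-ethoxy-4-phenyl-5-(triisopropylsilyloxy)chroman-2-one F4. LiBH4 would open the lactone to (R)-5-ethoxy-2-(3-hydroxy-1-phenylpropyl)-3-(triisopropylsilyloxy)phenol F5. TIPSCl (1.05 equiv) and imidazole in CH2Cl2 at 0 °C would then silylate the primary hydroxyl in preference to the hindered phenol and give 14. In 14 the lactone oxygen has become the free phenol O7, the peri oxygen is the silyl ether O1, and the ethoxy group sits para to the chain as O5.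

Step 16. Enolisation of the magnesium-chelated ketone, or ring opening and re-closure, may epimerise C3 during dealkylation. Cleavage of an ethyl ether is also slower than that of a methyl ether, which lengthens the exposure. Acid on work-up may cyclise the prenyl group onto the freed O5.
The fallback gives up stereoretentive dealkylation and corrects C3 afterwards. It sets out from 32 and comes back at 33. If the dealkylation delivers 33 mixed with its C3 epimer, (R)-3-[(2S,3S)-5-hydroxy-7-methoxy-2,3-dimethyl-6-(3-methylbut-2-en-1-yl)-4-oxochroman-8-yl]-3-phenylpropanoic acid F6, the mixture would be persilylated (TMSOTf, Et3N, CH2Cl2, 0 °C). Both epimers converge on the silyl enol ether trimethylsilyl (R)-3-[(S)-7-methoxy-2,3-dimethyl-6-(3-methylbut-2-en-1-yl)-4,5-bis(trimethylsilyloxy)-2H-chromen-8-yl]-3-phenylpropanoate F7. Protonolysis at −78 °C (HF·pyridine, THF) should deliver the proton to C3 anti to the C2 methyl group and return cis-configured 33.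

Step 14. Facial selectivity in the conjugate addition may be poor or reversed, since the fixed benzylic centre next to O1 may be mismatched with the catalyst. Prolonged exposure to the base may also equilibrate the cis product towards the trans isomer. A reversed sense alone would be met by the pseudo-enantiomeric alkaloid, which is a change of conditions only.
The change of approach is to give up catalyst control and to rely on separation and recycling. It sets out from 28 and comes back at 30. Cyclisation with an achiral tertiary amine (DABCO, toluene, rt) would give 30 together with its ring-B diastereomer, (2R,3S)-5-ethoxy-8-[(R)-3-hydroxy-1-phenylpropyl]-7-methoxy-2,3-dimethyl-6-(3-methylbut-2-en-1-yl)chroman-4-one F8. The two differ in their relation to the fixed benzylic centre and should be separable by chromatography; the unwanted isomer could be returned to 28 by base-induced ring opening and cyclised again.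

Step 11. Formylation may be incomplete at a carbon flanked by OH and OEt on a fully substituted ring, and excess formaldehyde may O-formylate the hydroxyl groups.
The fallback replaces direct formylation by halogenation and metalation. It sets out from 22 and comes back at 24. Iodination of the phenol at its only free ortho carbon (I2, morpholine, CH2Cl2, 0 °C; the alkene is inert to this reagent) would give 3-ethoxy-6-[(R)-3-hydroxy-1-phenylpropyl]-2-iodo-5-methoxy-4-(3-methylbut-2-en-1-yl)phenol F9. Deprotonation and iodine–lithium exchange (t-BuLi, 4.2 equiv, THF, −78 °C) followed by DMF would give 24.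

Step 4. The dilithium alkoxide–acetylide may aggregate and take up oxygen sluggishly, a slight excess of base may deprotonate the doubly activated propargylic and benzylic C–H and erode the stereocentre, and silylation of two different oxyanions in one flask may be incomplete.
The fallback separates protection from oxidation, so that a monolithium acetylide is oxidised. It sets out from 5 and comes back at 8. Silylation of the hydroxyl group first (TIPSCl, imidazole, DMF, rt) would give (S)-triisopropyl[(3-phenylpent-4-yn-1-yl)oxy]silane F10. A single equivalent of n-BuLi (THF, −78 °C), oxidation with LiOOt-Bu and trapping with TIPSOTf (1.2 equiv) would then give 8.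

## Further compounds

F1 | step 5 | 5,7-dihydroxy-4-phenyl-2H-chromen-2-one | O=C1C=C(c2ccccc2)c2c(O)cc(O)cc2O1
F2 | step 5 | 7-ethoxy-5-hydroxy-4-phenyl-2H-chromen-2-one | CCOc1cc(O)c2c(c1)OC(=O)C=C2c1ccccc1
F3 | step 5 | 7-ethoxy-4-phenyl-5-(triisopropylsilyloxy)-2H-chromen-2-one | CCOc1cc(O[Si](C(C)C)(C(C)C)C(C)C)c2c(c1)OC(=O)C=C2c1ccccc1
F4 | step 5 | (R)-7-ethoxy-4-phenyl-5-(triisopropylsilyloxy)chroman-2-one | CCOc1cc(O[Si](C(C)C)(C(C)C)C(C)C)c2[C@@H](c3ccccc3)CC(=O)Oc2c1
F5 | step 5 | (R)-5-ethoxy-2-(3-hydroxy-1-phenylpropyl)-3-(triisopropylsilyloxy)phenol | CCOc1cc(O)c([C@H](CCO)c2ccccc2)c(O[Si](C(C)C)(C(C)C)C(C)C)c1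
F6 | step 16 | (R)-3-[(2S,3S)-5-hydroxy-7-methoxy-2,3-dimethyl-6-(3-methylbut-2-en-1-yl)-4-oxochroman-8-yl]-3-phenylpropanoic acid | COc1c(CC=C(C)C)c(O)c2c(c1[C@H](CC(=O)O)c1ccccc1)O[C@@H](C)[C@H](C)C2=O
F7 | step 16 | trimethylsilyl (R)-3-[(S)-7-methoxy-2,3-dimethyl-6-(3-methylbut-2-en-1-yl)-4,5-bis(trimethylsilyloxy)-2H-chromen-8-yl]-3-phenylpropanoate | COc1c(CC=C(C)C)c(O[Si](C)(C)C)c2c(c1[C@H](CC(=O)O[Si](C)(C)C)c1ccccc1)O[C@@H](C)C(C)=C2O[Si](C)(C)C
F8 | step 14 | (2R,3S)-5-ethoxy-8-[(R)-3-hydroxy-1-phenylpropyl]-7-methoxy-2,3-dimethyl-6-(3-methylbut-2-en-1-yl)chroman-4-one | COc1c(CC=C(C)C)c(OCC)c2c(c1[C@H](CCO)c1ccccc1)O[C@H](C)[C@H](C)C2=O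
F9 | step 11 | 3-ethoxy-6-[(R)-3-hydroxy-1-phenylpropyl]-2-iodo-5-methoxy-4-(3-methylbut-2-en-1-yl)phenol | CCOc1c(I)c(O)c([C@H](CCO)c2ccccc2)c(OC)c1CC=C(C)C
F10 | step 4 | (S)-triisopropyl[(3-phenylpent-4-yn-1-yl)oxy]silane | C#C[C@H](CCO[Si](C(C)C)(C(C)C)C(C)C)c1ccccc1
A1 | alternative 1 | methyl (R)-3-[4-acetoxy-5-(2-diazopropanoyl)-6-ethoxy-2-methoxy-3-(3-methylbut-2-en-1-yl)phenyl]-3-phenylpropanoate | COc1c(CC=C(C)C)c(OC(C)=O)c(C(=O)C(C)=[N+]=[N-])c(OCC)c1[C@H](CC(=O)OC)c1ccccc1
A2 | alternative 1 | methyl (R)-3-[(2S,3R)-5-acetoxy-7-methoxy-2,3-dimethyl-6-(3-methylbut-2-en-1-yl)-4-oxochroman-8-yl]-3-phenylpropanoate | COc1c(CC=C(C)C)c(OC(C)=O)c2c(c1[C@H](CC(=O)OC)c1ccccc1)O[C@@H](C)[C@@H](C)C2=O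
A3 | alternative 2 | methyl (R)-3-[2-hydroxy-3-iodo-6-methoxy-4-(methoxymethoxy)-5-(3-methylbut-2-en-1-yl)phenyl]-3-phenylpropanoate | COc1c(CC=C(C)C)c(OCOC)c(I)c(O)c1[C@H](CC(=O)OC)c1ccccc1
A4 | alternative 2 | buta-1,2-diene | C=C=CC
A5 | alternative 2 | carbon monoxide | [C-]#[O+]
A6 | alternative 2 | methyl (R)-3-[(S)-7-methoxy-5-(methoxymethoxy)-2-methyl-3-methylene-6-(3-methylbut-2-en-1-yl)-4-oxochroman-8-yl]-3-phenylpropanoate | COc1c(CC=C(C)C)c(OCOC)c2c(c1[C@H](CC(=O)OC)c1ccccc1)O[C@@H](C)C(=C)C2=O
A7 | alternative 3 | methyl (R)-3-hydroxybutanoate | C[C@@H](O)CC(=O)OC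
A8 | alternative 3 | methyl (R)-3-{2-hydroxy-3-[(2R,3R)-3-hydroxy-2-methylbutanoyl]-6-methoxy-4-(methoxymethoxy)-5-(3-methylbut-2-en-1-yl)phenyl}-3-phenylpropanoate | COc1c(CC=C(C)C)c(OCOC)c(C(=O)[C@H](C)[C@@H](C)O)c(O)c1[C@H](CC(=O)OC)c1ccccc1
A9 | alternative 3 | methyl (R)-3-[(2S,3R)-7-methoxy-5-(methoxymethoxy)-2,3-dimethyl-6-(3-methylbut-2-en-1-yl)-4-oxochroman-8-yl]-3-phenylpropanoate | COc1c(CC=C(C)C)c(OCOC)c2c(c1[C@H](CC(=O)OC)c1ccccc1)O[C@@H](C)[C@@H](C)C2=O
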